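(All runs were computed for substances that don't exist; scatter was added.)

3 questions stand over one flask of Z: how much has reacted, and how much G and L it holds at the end.

| flask | Z | remark | time |
|---|---|---|---|
| winter | 0.034 M | run made earlier |  |
| spring | 0.075 M | run made earlier |  |
| flask | 0.050 M |  | 15 d |

| run | time / d | Z / % | G / % | L / % |
|---|---|---|---|---|
| winter | 2.50 | 24.5 | 16.7 | 13.7 |
| winter | 5.00 | 23.8 | 16.5 | 14.9 |
| winter | 6.00 | 23.8 | 15.8 | 15.0 |
| winter | 10.0 | 23.5 | 16.6 | 14.5 |
| spring | 0.625 | 27.2 | 14.6 | 6.7 |
| spring | 1.67 | 25.2 | 16.5 | 12.8 |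
| spring | 4.00 | 23.3 | 16.0 | 14.5 |
| spring | 10.0 | 23.6 | 15.4 | 14.5 |

(scatter of a reading: 0.5 percentage points)

- how much of the Z has reacted by 15 d
- how much G there is at 15 d, in percent of the Z charged
- how much L there is at 15 d, in percent of the Z charged

- what has gone from Z into another species counts as reacted, even if it can come back

We start from where the runs stop. From 4.00 d onward the winter and spring runs read alike, though the spring charge is twice the winter charge. The means of those readings are 23.6% Z, 16.1% G and 14.7% L. The flask's charge lies between the two, so we expect these levels there, and 76.4% of its Z reacted.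

Does 15 d reach them? We take the gap of L below its level to shrink as a first-order decay, the gap falling exponentially with rate times time. In the spring run the gap is 8 percentage points at 0.625 d and 1.9 points at 1.67 d, which gives 1.38 d⁻¹.

The weak link is that second gap: it stands at 1.9 points with a scatter of 0.5 points on the reading, and the span is short. So we reforge it. The winter reading at 2.50 d leaves 0.98 points, a smaller gap and so nearer the scatter, but set against the first spring gap, over the longer span, it gives the closing rate (the relaxation rate) 1.12 d⁻¹, slower than the first value. The gap then halves every 0.620 d, and 15 d holds 24.2 such halvings. We commit to the plateau.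

The forecast gives 76.4% reacted, 16% G and 14.7% L, holding that “its composition doesn't depend on concentration”.

The flask gives 76.2% reacted, 15.9% G and 14.8% L.

    Z ⇌ G (K = 0.670, k = 0.0980 h⁻¹)
    G ⇌ X (K = 0.750, k = 0.930 h⁻¹)
    X ⇌ J (K = 0.620, k = 0.0990 h⁻¹)
    J ⇌ Z (k = 0.130 h⁻¹)
    G ⇌ L (K = 0.930, k = 0.0490 h⁻¹)
    Z ⇌ Q (K = 1.10, k = 0.270 h⁻¹)

Left for 150 d, the flask still shows 76.2% reacted. Our closing rate, applied to the flask at 1.50 d, leaves a gap of 3 points, so L of 11.7%, and the flask holds 11.8%.

The same flask read at 6.0 d has had 9.68 halvings, which leaves a gap of 0.02 points and L at 14.7%. Computed, that flask holds 14.8% L.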